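**Plan**
- Retrosynthesis cuts, in this order: the two O–CH3 bonds (masked catechol); the C4–C5 bond of the pyrrolidinone ring, with a carboxyl group put back on C5; the acyl C2–N bond (acryloyl chloride); the benzylic C–N bond (tert-butyl glycinate plus a benzyl bromide); the benzylic C–Br bond; the three aryl C–Br bonds, back to 4-methylcatechol.
- Forward: the benzene ring is bought, then perbrominated, O-methylated and brominated at the methyl group. The glycine chain and the acryloyl group are joined to the benzylic carbon, the pyrrolidinone (the only ring made) closes by C4–C5 bond formation, and BBr3 frees the catechol.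
- Enabling feature: in the lactam ring, N1–C2(=O)–C3–C4 is a disguised N-acryloyl amide with C4 as its β-carbon, and C5 (the ring CH2 on nitrogen) is the α-carbon of an N-acylglycine. Loss of CO2 turns C5 into a nucleophilic α-amido radical placed to add to C4.
- Stereochemistry: the target has no stereocenter and no double-bond isomerism, so nothing has to be controlled.

Key step: step 7

**Step 1**
Reactants: 1 4-methylbenzene-1,2-diol (4-methylcatechol)
Product: 2 3,4,6-tribromo-5-methylbenzene-1,2-diol
Conditions: Br2 (3.1 equiv), AcOH, 15 °C to rt
Reagents that add atoms: bromine, BrBr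
Why: Electrophilic aromatic bromination: each of the three free ring positions is ortho or para to a hydroxyl group, so the catechol should take up exactly three bromine atoms and stop when the ring is fully substituted.

**Step 2**
Reactants: 2 3,4,6-tribromo-5-methylbenzene-1,2-diol
Product: 3 1,2,4-tribromo-5,6-dimethoxy-3-methylbenzene
Conditions: MeI (3 equiv), K2CO3, DMF, rt to 40 °C
Reagents that add atoms: iodomethane, CI
Why: Williamson ether synthesis: the acidic bromocatechol is deprotonated by K2CO3 and both phenoxides are methylated by SN2 attack on iodomethane, which masks the oxidizable catechol for the radical and photoredox steps.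

**Step 3**
Reactants: 3 1,2,4-tribromo-5,6-dimethoxy-3-methylbenzene
Product: 4 1,2,4-tribromo-3-(bromomethyl)-5,6-dimethoxybenzene (2,3,6-tribromo-4,5-dimethoxybenzyl bromide)
Conditions: NBS (1.05 equiv), AIBN (cat.), PhCF3, 80 °C
Reagents that add atoms: N-bromosuccinimide, O=C1CCC(=O)N1Br
Why: Wohl–Ziegler radical bromination: with every ring position occupied only the benzylic methyl hydrogens can react, and the two ortho bromines should hold the reaction at the monobromide.

**Step 4**
Reactants: 4 1,2,4-tribromo-3-(bromomethyl)-5,6-dimethoxybenzene; 5 tert-butyl glycinate (free base, 3 equiv)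
Product: 6 tert-butyl N-[(2,3,6-tribromo-4,5-dimethoxyphenyl)methyl]glycinate
Conditions: K2CO3, MeCN, rt to 50 °C
Reagents that add atoms: none
Why: SN2 N-alkylation of a primary amine by a benzylic bromide: the excess of glycinate and the two ortho bromines of the electrophile should suppress a second benzylation.

**Step 5**
Reactants: 6 tert-butyl N-[(2,3,6-tribromo-4,5-dimethoxyphenyl)methyl]glycinate; 7 acryloyl chloride
Product: 8 tert-butyl N-acryloyl-N-[(2,3,6-tribromo-4,5-dimethoxyphenyl)methyl]glycinate
Conditions: iPr2NEt, CH2Cl2, −20 °C to 0 °C
Reagents that add atoms: none
Why: N-acylation of a secondary amine by an acid chloride (Schotten–Baumann type), run cold with a hindered base so that aza-Michael addition to the new acrylamide does not compete.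

**Step 6**
Reactants: 8 tert-butyl N-acryloyl-N-[(2,3,6-tribromo-4,5-dimethoxyphenyl)methyl]glycinate
Product: 9 N-acryloyl-N-[(2,3,6-tribromo-4,5-dimethoxyphenyl)methyl]glycine
Conditions: TFA/CH2Cl2 (1:3), 0 °C to rt
Reagents that add atoms: none
Why: Acidolysis of the tert-butyl ester through the tert-butyl cation, which loses a proton as 2-methylpropene; the acrylamide, the aryl methyl ethers and the aryl bromides are inert to TFA.

**Step 7**
Reactants: 9 N-acryloyl-N-[(2,3,6-tribromo-4,5-dimethoxyphenyl)methyl]glycine
Product: 12 1-[(2,3,6-tribromo-4,5-dimethoxyphenyl)methyl]pyrrolidin-2-one, via aminomethyl radical 10 (not isolated), via lactam C3 radical 11 (not isolated)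
Conditions: Ir[dF(CF3)ppy]2(dtbbpy)PF6 (2 mol %), K2HPO4 (1.2 equiv), degassed DMF (0.01 M), blue LEDs (450 nm), 30 °C
Reagents that add atoms: none
Why: Proposed new method: the photoexcited trivalent iridium complex should oxidize the carboxylate of 9, CO2 is lost, and the N-acyl aminomethyl radical 10 adds through carbon to the β-carbon of the acrylamide to give the α-carbonyl radical 11, which divalent iridium reduces to the amide enolate that is protonated to 12. The closest known reaction types are the intermolecular photoredox decarboxylative Giese addition of N-acyl α-amino acids to acrylates and acrylamides, and the 5-endo-trig cyclization of carbamoylmethyl radicals onto enamides, which closes the same five-atom array with the amide reversed. The pyrrolidinone closes in the 5-endo-trig mode, which a radical can follow here because the competing 4-exo attack at the α-carbon would give a strained β-lactam with an unstabilized primary radical and is reversible, whereas 5-endo closure gives a stabilized α-amide radical that is removed irreversibly by reduction. No stereocenter is formed. The step needs ring closure to win over intermolecular Giese addition and acrylamide oligomerization, which high dilution and the matched polarity of a nucleophilic radical with an electron-poor alkene should secure, the reactive amide rotamer being replenished by C–N rotation. It also needs the three aryl C–Br bonds to survive, which should hold because the reduced photocatalyst is too weak a reductant to cleave bromoarenes and no tin or silyl radical is present to abstract bromine.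

**Step 8**
Reactants: 12 1-[(2,3,6-tribromo-4,5-dimethoxyphenyl)methyl]pyrrolidin-2-one
Product: 13 1-[(2,3,6-tribromo-4,5-dihydroxyphenyl)methyl]pyrrolidin-2-one (target)
Conditions: BBr3 (5 equiv), CH2Cl2, −78 °C to rt; then H2O
Reagents that add atoms: none
Why: Lewis acid ether cleavage: BBr3 binds each methoxy oxygen and bromide attacks the methyl group by SN2, the extra equivalents covering the reagent held by the lactam carbonyl, while the aryl bromides and the N-benzyl lactam should stay untouched.

**Compound list**
1 | 4-methylbenzene-1,2-diol (4-methylcatechol) | Cc1ccc(O)c(O)c1 | starting material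
2 | 3,4,6-tribromo-5-methylbenzene-1,2-diol | Cc1c(Br)c(O)c(O)c(Br)c1Br | intermediate
3 | 1,2,4-tribromo-5,6-dimethoxy-3-methylbenzene | Cc1c(Br)c(OC)c(OC)c(Br)c1Br | intermediate
4 | 1,2,4-tribromo-3-(bromomethyl)-5,6-dimethoxybenzene | BrCc1c(Br)c(OC)c(OC)c(Br)c1Br | intermediate
5 | tert-butyl glycinate | NCC(=O)OC(C)(C)C | starting material
6 | tert-butyl N-[(2,3,6-tribromo-4,5-dimethoxyphenyl)methyl]glycinate | CC(C)(C)OC(=O)CNCc1c(Br)c(OC)c(OC)c(Br)c1Br | intermediate
7 | acryloyl chloride | C=CC(=O)Cl | starting material
8 | tert-butyl N-acryloyl-N-[(2,3,6-tribromo-4,5-dimethoxyphenyl)methyl]glycinate | C=CC(=O)N(CC(=O)OC(C)(C)C)Cc1c(Br)c(OC)c(OC)c(Br)c1Br | intermediate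
9 | N-acryloyl-N-[(2,3,6-tribromo-4,5-dimethoxyphenyl)methyl]glycine | C=CC(=O)N(CC(=O)O)Cc1c(Br)c(OC)c(OC)c(Br)c1Br | intermediate
10 | aminomethyl radical: [acryloyl(2,3,6-tribromo-4,5-dimethoxybenzyl)amino]methyl radical, not isolated | [CH2]N(Cc1c(Br)c(OC)c(OC)c(Br)c1Br)C(=O)C=C | intermediate
11 | lactam C3 radical: 1-(2,3,6-tribromo-4,5-dimethoxybenzyl)-2-oxopyrrolidin-3-yl radical, not isolated | O=C1[CH]CCN1Cc1c(Br)c(OC)c(OC)c(Br)c1Br | intermediate
12 | 1-[(2,3,6-tribromo-4,5-dimethoxyphenyl)methyl]pyrrolidin-2-one | O=C1CCCN1Cc1c(Br)c(OC)c(OC)c(Br)c1Br | intermediate
13 | 1-[(2,3,6-tribromo-4,5-dihydroxyphenyl)methyl]pyrrolidin-2-one | O=C1CCCN1Cc1c(Br)c(O)c(O)c(Br)c1Br | target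

**Step count**
Total steps: 8. Longest linear sequence: 8 steps, from 4-methylcatechol 1 to the target 13.

**Steps most likely to fail**

Step 7 (Proposed new method). The 5-endo closure may be too slow, so that the aminomethyl radical is intercepted first: by addition to the acrylamide of a second molecule and oligomerization, by hydrogen abstraction from the medium, or by attack on a bromine-bearing ortho carbon of its own arene. The fallback sets out from benzyl bromide 4 and gives up making the ring. Pyrrolidin-2-one F1 is deprotonated with NaH in DMF at 0 °C and the lactam anion is N-alkylated by 4 (SN2 at the benzylic carbon, a standard lactam N-benzylation). This should give 12, where the route is rejoined before step 8; steps 4 to 7 are then not needed.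

Step 4. The product amine may be benzylated a second time, or displacement at the hindered benzylic carbon may be slow enough for the glycinate to condense with itself. The fallback sets out from 4 and replaces the substitution by a reductive amination. Kornblum oxidation of 4 (DMSO, NaHCO3, 100 °C) should give 2,3,6-tribromo-4,5-dimethoxybenzaldehyde F2. Condensation of F2 with tert-butyl glycinate 5 and reduction of the imine with NaBH(OAc)3 and AcOH in 1,2-dichloroethane at rt should give the monoalkylated amine 6, where the route is rejoined before step 5.

Step 1. Excess bromine may oxidize the electron-rich catechol to the ortho-quinone, or brominate the benzylic carbon through a quinone methide tautomer, before the third ring position is substituted. The fallback sets out from 1 and inverts the order of masking and halogenation. O-Methylation of 1 (MeI, K2CO3, DMF) gives 3,4-dimethoxytoluene F3, which is also commercially available. Exhaustive bromination of F3 with excess Br2 and Fe powder (FeBr3 formed in the flask) in CH2Cl2 at rt to 40 °C should give 3 directly, where the route is rejoined before step 3; step 2 is then not needed.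

**Further compounds**
F1 | step 7 | pyrrolidin-2-one | O=C1CCCN1
F2 | step 4 | 2,3,6-tribromo-4,5-dimethoxybenzaldehyde | O=Cc1c(Br)c(OC)c(OC)c(Br)c1Br
F3 | step 1 | 3,4-dimethoxytoluene (1,2-dimethoxy-4-methylbenzene) | Cc1ccc(OC)c(OC)c1
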